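**Retrosynthetic overview**
- As written, the target is a cis-fused decalin: H-5 and the angular CH3 lie on the same face, the CH2OAr group is on that face too, and the OAc is on the opposite face. It is therefore a 5-epi-drimane, and the ring fusion is made by cuprate methylation, not taken from a trans-drimane.
- Late disconnections: C2–OAc (enolate oxidation of the C3 ketone, then acetylation), then the aryl ether C11–O (Mitsunobu with isofraxidin), then C9–C11 together with the exocyclic methylene (allylsilane plus formaldehyde, SE2′).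
- Earlier: allylsilane from an enol triflate, which comes from Me2CuLi addition to a 4a-H octalone (angular methyl enters cis to H-5).
- No ring is built from acyclic material: ring A is the saturated ring of 6-methoxy-2-tetralone (gem-dimethylated first), ring B is its anisole ring, released second as a cyclohexenone by Birch reduction.
- Absolute configuration: CBS reduction (temporary C3 carbinol that masks the ketone) and an amine-catalysed enantioselective olefin isomerisation (C5); C10, C9 and C2 follow by substrate control.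

Locants in the Why lines are drimane locants: C1–C5 and C10 form ring A, C5–C10 form ring B, C11 is the CH2O carbon, C12 the exocyclic CH2.

Of the two pseudoenantiomeric cinchona primary amines, the one used in step 4 is chosen so that it protonates the face giving (4aS)-7.

**Step 1**
Reactants: 1 6-methoxy-2-tetralone
Product: 3 6-methoxy-1,1-dimethyl-3,4-dihydronaphthalen-2(1H)-one, via monomethyl tetralone 2 (not isolated)
Conditions: NaH (2.5 equiv), MeI (3 equiv), THF, 0 °C → rt
Reagents that add atoms: iodomethane CI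
Why: Twofold enolate C-alkylation at the benzylic α-carbon (future C4), the only position whose enolate is conjugated with the arene, installs the gem-dimethyl group; no stereocentre.

**Step 2**
Reactants: 3 6-methoxy-1,1-dimethyl-3,4-dihydronaphthalen-2(1H)-one
Product: 4 (2R)-6-methoxy-1,1-dimethyl-1,2,3,4-tetrahydronaphthalen-2-ol
Conditions: (S)-Me-CBS oxazaborolidine (10 mol %), BH3·SMe2 (0.7 equiv), THF, −20 °C; MeOH
Reagents that add atoms: none
Why: Corey–Bakshi–Shibata reduction: the ketone binds with its large quaternary benzylic flank away from the catalyst, so hydride reaches one face and sets the temporary C3 carbinol as R (it masks the C3 ketone until step 9).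

**Step 3**
Reactants: 4 (2R)-6-methoxy-1,1-dimethyl-1,2,3,4-tetrahydronaphthalen-2-ol
Product: 6 (6R)-6-hydroxy-5,5-dimethyl-3,4,5,6,7,8-hexahydronaphthalen-2(1H)-one, via Birch dienol ether 5 (not isolated)
Conditions: Li, NH3(l), t-BuOH, THF, −78 → −33 °C; NH4Cl; then (CO2H)2, THF–H2O, rt
Reagents that add atoms: water O
Why: Birch reduction leaves the donor-bearing carbons sp2 (methyl enol ether plus the tetrasubstituted C5=C10 olefin), and oxalic acid hydrolyses only the enol ether to the β,γ-unsaturated C8 ketone without conjugation; the C3 carbinol is untouched.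

**Step 4**
Reactants: 6 (6R)-6-hydroxy-5,5-dimethyl-3,4,5,6,7,8-hexahydronaphthalen-2(1H)-one
Product: 7 (4aS,6R)-6-hydroxy-5,5-dimethyl-4,4a,5,6,7,8-hexahydronaphthalen-2(3H)-one
Conditions: 9-amino-9-deoxy-epi-quinidine or 9-amino-9-deoxy-epi-quinine (10 mol %, whichever gives the 4aS enone), PhCO2H (20 mol %), PhMe, −20 °C
Reagents that add atoms: none
Why: Amine-catalysed enantioselective olefin isomerisation: the primary amine forms a dienamine across C8–C9–C10–C5 and the protonated quinuclidine delivers H to one face of C5 (5S), a sense matched with the substrate's own preference for the epimer with the C3 hydroxyl and the C5–C6 bond both equatorial.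

**Step 5**
Reactants: 7 (4aS,6R)-6-hydroxy-5,5-dimethyl-4,4a,5,6,7,8-hexahydronaphthalen-2(3H)-one
Product: 9 (4aS,6R,8aS)-6-hydroxy-5,5,8a-trimethyl-3,4,4a,5,6,7,8,8a-octahydronaphthalen-2-yl trifluoromethanesulfonate, via dilithium enolate alkoxide 8 (not isolated)
Conditions: Me2CuLi (3.5 equiv, from MeLi and CuI), Et2O, −40 → 0 °C; then PhNTf2 (1.2 equiv), THF, 0 °C → rt; NH4Cl
Reagents that add atoms: lithium dimethylcuprate [Li+].C[Cu-]C; N-phenylbis(trifluoromethanesulfonimide) O=S(=O)(N(c1ccccc1)S(=O)(=O)C(F)(F)F)C(F)(F)F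
Why: Gilman conjugate addition: methyl adds to C10 anti to the bulky C4 substituent on the adjacent C5, i.e. on the face of H-5, giving the cis ring fusion (10S), and the regiodefined C8 enolate is trapped as the enol triflate while the hindered C3 lithium alkoxide stays untouched.

**Step 6**
Reactants: 9 (4aS,6R,8aS)-6-hydroxy-5,5,8a-trimethyl-3,4,4a,5,6,7,8,8a-octahydronaphthalen-2-yl trifluoromethanesulfonate
Product: 10 (2R,4aR,8aS)-1,1,4a-trimethyl-6-[(trimethylsilyl)methyl]-1,2,3,4,4a,7,8,8a-octahydronaphthalen-2-ol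
Conditions: Me3SiCH2MgCl (3 equiv), Pd(PPh3)4 (5 mol %), THF, 0 °C → rt
Reagents that add atoms: (trimethylsilyl)methylmagnesium chloride C[Si](C)(C)C[Mg]Cl
Why: Kumada–Corriu coupling (oxidative addition of the enol triflate to zerovalent palladium, transmetalation, reductive elimination); the Grignard has no β-hydrogen, the stereocentres are untouched and the free hydroxyl only consumes one equivalent of reagent.

**Step 7**
Reactants: 10 (2R,4aR,8aS)-1,1,4a-trimethyl-6-[(trimethylsilyl)methyl]-1,2,3,4,4a,7,8,8a-octahydronaphthalen-2-ol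
Product: 11 (2R,4aS,5S,8aS)-5-(hydroxymethyl)-1,1,4a-trimethyl-6-methylidenedecahydronaphthalen-2-ol
Conditions: (CH2O)n (1.5 equiv), Me2AlCl (3 equiv), CH2Cl2, −78 → −20 °C; aq. KNaC4H4O6
Reagents that add atoms: formaldehyde C=O
Why: Hosomi–Sakurai (SE2′) hydroxymethylation: C9 attacks Me2AlCl-activated formaldehyde and loss of the silyl group leaves the C8=C12 exocyclic olefin regiospecifically; attack comes from the convex β face of the cis-decalin (the α face of C9 is covered by ring A), so C11 ends up cis to the angular methyl (9S).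

**Step 8**
Reactants: 11 (2R,4aS,5S,8aS)-5-(hydroxymethyl)-1,1,4a-trimethyl-6-methylidenedecahydronaphthalen-2-ol; 12 isofraxidin (7-hydroxy-6,8-dimethoxy-2H-chromen-2-one)
Product: 13 7-{[(1S,4aS,6R,8aS)-6-hydroxy-5,5,8a-trimethyl-2-methylidenedecahydronaphthalen-1-yl]methoxy}-6,8-dimethoxy-2H-chromen-2-one
Conditions: PPh3, DIAD, THF, 0 °C → rt
Reagents that add atoms: none
Why: Mitsunobu etherification: the acidic phenol displaces the oxyphosphonium of the primary C11 alcohol (SN2 at CH2, no stereocentre touched), while the hindered neopentyl C3 alcohol does not react.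

**Step 9**
Reactants: 13 7-{[(1S,4aS,6R,8aS)-6-hydroxy-5,5,8a-trimethyl-2-methylidenedecahydronaphthalen-1-yl]methoxy}-6,8-dimethoxy-2H-chromen-2-one
Product: 14 6,8-dimethoxy-7-{[(1S,4aS,8aS)-5,5,8a-trimethyl-2-methylidene-6-oxodecahydronaphthalen-1-yl]methoxy}-2H-chromen-2-one
Conditions: Dess–Martin periodinane, pyridine, CH2Cl2, rt
Reagents that add atoms: none
Why: Dess–Martin oxidation of the secondary C3 carbinol under neutral conditions that spare the exocyclic olefin, the coumarin and the aryl ether; the temporary C3 stereocentre is erased.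

**Step 10**
Reactants: 14 6,8-dimethoxy-7-{[(1S,4aS,8aS)-5,5,8a-trimethyl-2-methylidene-6-oxodecahydronaphthalen-1-yl]methoxy}-2H-chromen-2-one
Product: 16 7-{[(1S,4aS,7R,8aS)-7-hydroxy-5,5,8a-trimethyl-2-methylidene-6-oxodecahydronaphthalen-1-yl]methoxy}-6,8-dimethoxy-2H-chromen-2-one, via potassium enolate 15 (not isolated)
Conditions: KN(SiMe3)2 (1.1 equiv), THF, −78 °C; then 2-(phenylsulfonyl)-3-phenyloxaziridine, −78 °C; NH4Cl
Reagents that add atoms: 2-(phenylsulfonyl)-3-phenyloxaziridine O=S(=O)(N1OC1c1ccccc1)c1ccccc1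
Why: Davis enolate oxidation: C4 is quaternary so only the C2 enolate can form, and the oxaziridine attacks its α face because the β face is flanked by the syn-axial C10 and C4β methyls (ring A chair as in 3-oxo-triterpenoids), giving the equatorial 2α-alcohol (2R).

**Step 11**
Reactants: 16 7-{[(1S,4aS,7R,8aS)-7-hydroxy-5,5,8a-trimethyl-2-methylidene-6-oxodecahydronaphthalen-1-yl]methoxy}-6,8-dimethoxy-2H-chromen-2-one
Product: 17 (2R,4aS,8S,8aS)-8-{[(6,8-dimethoxy-2-oxo-2H-chromen-7-yl)oxy]methyl}-4,4,8a-trimethyl-7-methylidene-3-oxodecahydronaphthalen-2-yl acetate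
Conditions: Ac2O, pyridine, DMAP (cat.), CH2Cl2, 0 °C
Reagents that add atoms: acetic anhydride CC(=O)OC(C)=O
Why: DMAP-catalysed O-acetylation with retention at C2 under mild base, so the α-acetoxy ketone is not epimerised, giving the target.

**Compound list**
1 | 6-methoxy-3,4-dihydronaphthalen-2(1H)-one (6-methoxy-2-tetralone) | COc1ccc2c(c1)CCC(=O)C2 | starting material
2 | 6-methoxy-1-methyl-3,4-dihydronaphthalen-2(1H)-one (racemic, not isolated) | COc1ccc2c(c1)CCC(=O)C2C | intermediate
3 | 6-methoxy-1,1-dimethyl-3,4-dihydronaphthalen-2(1H)-one | COc1ccc2c(c1)CCC(=O)C2(C)C | intermediate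
4 | (2R)-6-methoxy-1,1-dimethyl-1,2,3,4-tetrahydronaphthalen-2-ol | COc1ccc2c(c1)CC[C@@H](O)C2(C)C | intermediate
5 | (2R)-6-methoxy-1,1-dimethyl-1,2,3,4,5,8-hexahydronaphthalen-2-ol (Birch 1,4-diene, present as its lithium alkoxide, not isolated) | COC1=CCC2=C(C1)CC[C@@H](O)C2(C)C | intermediate
6 | (6R)-6-hydroxy-5,5-dimethyl-3,4,5,6,7,8-hexahydronaphthalen-2(1H)-one (β,γ-unsaturated ketone) | O=C1CCC2=C(C1)CC[C@@H](O)C2(C)C | intermediate
7 | (4aS,6R)-6-hydroxy-5,5-dimethyl-4,4a,5,6,7,8-hexahydronaphthalen-2(3H)-one (H-4a and H-6 cis) | O=C1CC[C@@H]2C(C)(C)[C@H](O)CCC2=C1 | intermediate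
8 | dilithium (4aS,6R,8aS)-5,5,8a-trimethyl-3,4,4a,5,6,7,8,8a-octahydronaphthalene-2,6-diolate (enolate and alkoxide, not isolated) | [Li+].[Li+].[O-]C=1CC[C@@H]2C(C)(C)[C@H]([O-])CC[C@]2(C)C=1 | intermediate
9 | (4aS,6R,8aS)-6-hydroxy-5,5,8a-trimethyl-3,4,4a,5,6,7,8,8a-octahydronaphthalen-2-yl trifluoromethanesulfonate (cis-fused) | O=S(=O)(OC=1CC[C@@H]2C(C)(C)[C@H](O)CC[C@]2(C)C=1)C(F)(F)F | intermediate
10 | (2R,4aR,8aS)-1,1,4a-trimethyl-6-[(trimethylsilyl)methyl]-1,2,3,4,4a,7,8,8a-octahydronaphthalen-2-ol (cis-fused allylsilane) | C[Si](C)(C)CC=1CC[C@@H]2C(C)(C)[C@H](O)CC[C@]2(C)C=1 | intermediate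
11 | (2R,4aS,5S,8aS)-5-(hydroxymethyl)-1,1,4a-trimethyl-6-methylidenedecahydronaphthalen-2-ol | C=C1CC[C@@H]2C(C)(C)[C@H](O)CC[C@]2(C)[C@H]1CO | intermediate
12 | isofraxidin (7-hydroxy-6,8-dimethoxy-2H-chromen-2-one) | COc1cc2ccc(=O)oc2c(OC)c1O | starting material
13 | 7-{[(1S,4aS,6R,8aS)-6-hydroxy-5,5,8a-trimethyl-2-methylidenedecahydronaphthalen-1-yl]methoxy}-6,8-dimethoxy-2H-chromen-2-one | C=C1CC[C@@H]2C(C)(C)[C@H](O)CC[C@]2(C)[C@H]1COc1c(OC)cc2ccc(=O)oc2c1OC | intermediate
14 | 6,8-dimethoxy-7-{[(1S,4aS,8aS)-5,5,8a-trimethyl-2-methylidene-6-oxodecahydronaphthalen-1-yl]methoxy}-2H-chromen-2-one | C=C1CC[C@@H]2C(C)(C)C(=O)CC[C@]2(C)[C@H]1COc1c(OC)cc2ccc(=O)oc2c1OC | intermediate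
15 | potassium enolate of 14 (C2=C3 enolate in drimane locants, not isolated) | [K+].C=C1CC[C@@H]2C(C)(C)C([O-])=CC[C@]2(C)[C@H]1COc1c(OC)cc2ccc(=O)oc2c1OC | intermediate
16 | 7-{[(1S,4aS,7R,8aS)-7-hydroxy-5,5,8a-trimethyl-2-methylidene-6-oxodecahydronaphthalen-1-yl]methoxy}-6,8-dimethoxy-2H-chromen-2-one | C=C1CC[C@@H]2C(C)(C)C(=O)[C@H](O)C[C@]2(C)[C@H]1COc1c(OC)cc2ccc(=O)oc2c1OC | intermediate
17 | (2R,4aS,8S,8aS)-8-{[(6,8-dimethoxy-2-oxo-2H-chromen-7-yl)oxy]methyl}-4,4,8a-trimethyl-7-methylidene-3-oxodecahydronaphthalen-2-yl acetate (CNP0183157.2) | C=C1CC[C@@H]2C(C)(C)C(=O)[C@H](OC(C)=O)C[C@]2(C)[C@H]1COc1c(OC)cc2ccc(=O)oc2c1OC | target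

**Step count and risks**
Total steps: 11. Longest linear sequence: 11 steps (1 → 17); isofraxidin 12 enters at step 8.

The three steps most likely to fail are step 4, step 7 and step 10.

In step 4 the gem-dimethyl group next to the carbon being protonated may lower the rate or the selectivity of the catalyst. The fallback sets out from 6 and comes back at 7. Compound 6 is stirred with 2 M HCl in THF, so that the dienol equilibrates to the conjugated enones under substrate (thermodynamic) control. Compound 7 forms together with its C-4a epimer (4aR,6R)-6-hydroxy-5,5-dimethyl-4,4a,5,6,7,8-hexahydronaphthalen-2(3H)-one F1, estimated at about 3:1 in favour of 7 because 7 has the hydroxyl and the ring bond both equatorial. The two are separated by chromatography, and F1 is put back into the same acid so that material funnels to 7.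

In step 7 the exocyclic olefin of the product can react further with formaldehyde (ene or Prins), and the face selectivity at C9 rests on a conformational argument. The fallback sets out from 7 and comes back at 11, replacing the allylsilane chemistry by an aldol and a methylenation. Me2CuLi is added as in step 5, but enolate 8 is trapped with gaseous formaldehyde on its convex face to give (1S,4aS,6R,8aS)-6-hydroxy-1-(hydroxymethyl)-5,5,8a-trimethyloctahydronaphthalen-2(1H)-one F2. The primary hydroxyl is silylated (t-BuMe2SiCl, imidazole) to (1S,4aS,6R,8aS)-1-{[tert-butyl(dimethyl)silyl]oxymethyl}-6-hydroxy-5,5,8a-trimethyloctahydronaphthalen-2(1H)-one F3. The ketone is methylenated without base (Zn, CH2Br2, TiCl4), so that the epimerisable C9 centre is kept, giving (2R,4aS,5S,8aS)-5-{[tert-butyl(dimethyl)silyl]oxymethyl}-1,1,4a-trimethyl-6-methylidenedecahydronaphthalen-2-ol F4. n-Bu4NF then gives 11.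

In step 10 the strong base may attack the coumarin lactone. The fallback sets out from 14 and comes back at 17 without any strong base. Soft enolisation (Me3SiOTf, Et3N, CH2Cl2, 0 °C) gives the silyl enol ether 6,8-dimethoxy-7-{[(1S,4aS,8aS)-5,5,8a-trimethyl-2-methylidene-6-[(trimethylsilyl)oxy]-1,2,3,4,4a,5,8,8a-octahydronaphthalen-1-yl]methoxy}-2H-chromen-2-one F5. Pb(OAc)4 in CH2Cl2 at 0 °C then acetoxylates it on the same open α face and gives the acetate 17 directly.

**Further compounds**
F1 | step 4 | (4aR,6R)-6-hydroxy-5,5-dimethyl-4,4a,5,6,7,8-hexahydronaphthalen-2(3H)-one | O=C1CC[C@H]2C(C)(C)[C@H](O)CCC2=C1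
F2 | step 7 | (1S,4aS,6R,8aS)-6-hydroxy-1-(hydroxymethyl)-5,5,8a-trimethyloctahydronaphthalen-2(1H)-one | O=C1CC[C@@H]2C(C)(C)[C@H](O)CC[C@]2(C)[C@H]1CO
F3 | step 7 | (1S,4aS,6R,8aS)-1-{[tert-butyl(dimethyl)silyl]oxymethyl}-6-hydroxy-5,5,8a-trimethyloctahydronaphthalen-2(1H)-one | O=C1CC[C@@H]2C(C)(C)[C@H](O)CC[C@]2(C)[C@H]1CO[Si](C)(C)C(C)(C)C
F4 | step 7 | (2R,4aS,5S,8aS)-5-{[tert-butyl(dimethyl)silyl]oxymethyl}-1,1,4a-trimethyl-6-methylidenedecahydronaphthalen-2-ol | C=C1CC[C@@H]2C(C)(C)[C@H](O)CC[C@]2(C)[C@H]1CO[Si](C)(C)C(C)(C)C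
F5 | step 10 | 6,8-dimethoxy-7-{[(1S,4aS,8aS)-5,5,8a-trimethyl-2-methylidene-6-[(trimethylsilyl)oxy]-1,2,3,4,4a,5,8,8a-octahydronaphthalen-1-yl]methoxy}-2H-chromen-2-one | C=C1CC[C@@H]2C(C)(C)C(O[Si](C)(C)C)=CC[C@]2(C)[C@H]1COc1c(OC)cc2ccc(=O)oc2c1OC
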